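**Strategy.** The pyran ring of the target (ring O, arene carbon, benzylic CH, quaternary C–CH3, O–CH) is read as a reduced γ-pyranone. Everything rests on one annulation: the α-carbon of a spiro cyclopentanone is acylated by 2,4,6-trifluorobenzoyl chloride, which makes the bond between the later benzylic and quaternary carbons, and the ketone oxygen of the resulting triketone then displaces an ortho fluoride, which makes the aryl ether bond. The precursor is a menthone-derived spirodiketone; the product is a flat cyclopenta-fused difluorochromone. Its three pyran stereocentres are afterwards set from the convex face by reductive methylation and ionic hydrogenation, and the remaining fluorides become the phenols.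

Key step: step 4

Remark on the starting material: commercial (−)-menthone (1) contains some isomenthone; both carry the same (5R) methyl centre and the isopropyl-bearing centre is erased in step 5, so the mixture is assumed to serve equally.

Locants used below: cyclopenta[b]chromene numbering (C1, C2, spiro C3, C3a, O4, C4a, C5–C8, C8a, C9, C9a) and primed locants for the six-membered carbocycle (C1' = C3, C2', C3' bearing isopropyl, C6' bearing methyl).

**Step 1**
Reactants: 1 (−)-menthone; 2 ethyl formate
Product: 3 hydroxymethylene menthone (chelated enol of the 2-formyl ketone)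
Conditions: NaH, HCO2Et, cat. EtOH, Et2O, 0 °C → rt; then aq HCl
Reagents that add atoms: ethyl formate 2, CCOC=O
Why: Crossed Claisen condensation (formylation) under equilibrating conditions occurs only at the CH2 flank of the ketone, because only that product is drained as a stabilised β-ketoaldehyde enolate; no stereocentre is formed and the methyl-bearing centre is not enolisable.

**Step 2**
Reactants: 3 hydroxymethylene menthone; 4 allyl methyl carbonate
Product: 5 2-allyl-2-formyl ketone (allyl trans and formyl cis to the neighbouring methyl)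
Conditions: Pd(PPh3)4 (2 mol %), THF, rt
Reagents that add atoms: allyl methyl carbonate 4, C=CCOC(=O)OC
Why: Tsuji–Trost allylation of the soft β-ketoaldehyde enolate by the π-allyl complex formed from zerovalent palladium gives C-allylation (any O-allyl enol ether re-ionises), and allylic 1,3-strain with the planar formyl enolate holds the neighbouring methyl pseudo-axial so that the allyl group enters anti to it and sets the quaternary centre.

**Step 3**
Reactants: 5 2-allyl-2-formyl ketone
Product: 6 spirodiketone
Conditions: [Rh(Ph2PCH2CH2PPh2)(acetone)2]BF4 (5 mol %), acetone, rt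
Reagents that add atoms: none
Why: Intramolecular alkene hydroacylation of a 2,2-disubstituted pent-4-enal (oxidative addition of the formyl C–H bond to monovalent rhodium, alkene insertion, reductive elimination) closes the cyclopentanone without touching the quaternary stereocentre, and the fully substituted α-carbon disfavours decarbonylation.

**Step 4**
Reactants: 6 spirodiketone; 7 2,4,6-trifluorobenzoyl chloride
Product: 10 difluorochromone ketone, via lithium enolate 8 (not isolated), via lithium triketonate 9 (not isolated)
Conditions: LiN(SiMe3)2 (2.2 equiv), THF, −78 °C; 7; then −78 → 65 °C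
Reagents that add atoms: 2,4,6-trifluorobenzoyl chloride 7, O=C(Cl)c1c(F)cc(F)cc1F
Why: LiN(SiMe3)2 removes a proton from the only accessible α-position of 6 (the cyclopentanone CH2, since the other α-carbon is the quaternary spiro carbon and the cyclohexanone CH is shielded by isopropyl) to give enolate 8, which is C-acylated by 7; the second equivalent of base turns the 2-aroyl-1,3-diketone into chelated enolate 9, whose cyclopentanone-derived oxygen attacks an ortho C–F carbon on warming and expels fluoride through a Meisenheimer intermediate. The closest known reaction type is the tandem C-acylation/intramolecular SNAr of ketone enolates with 2-fluorobenzoyl chlorides that is used to make chromones and, with nitrogen, 4-quinolones. The γ-pyranone ring is closed by a 6-endo-trig addition–elimination at the β-carbon of the fluoro-substituted aryl ketone. No stereocentre is created, because O4, C3a, C9a and C9 end up in a flat vinylogous ester, and the quaternary spiro centre and the methyl centre are not enolisable and stay untouched. The step needs C- over O-acylation, which the lithium enolate in THF favours and which excess enolate corrects by acyl transfer, and it needs a single site of arylation, which is secured because the two ortho fluorides of the symmetric 2,4,6-trifluorophenyl group are equivalent, the para fluoride cannot be reached, and three fluorines plus the acyl group activate the ring.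

**Step 5**
Reactants: 10 difluorochromone ketone; 11 N-phenylbis(trifluoromethanesulfonimide)
Product: 13 enol triflate, via potassium enolate 12 (not isolated)
Conditions: KN(SiMe3)2, THF, −78 °C; PhN(SO2CF3)2, −78 → 0 °C; aq NH4Cl
Reagents that add atoms: N-phenylbis(trifluoromethanesulfonimide) 11, O=S(=O)(N(c1ccccc1)S(=O)(=O)C(F)(F)F)C(F)(F)F
Why: The only acidic C–H left is the isopropyl-bearing CH next to the cyclohexanone (the chromone has no α- or γ-hydrogen), so enolate O-sulfonylation gives a single enol triflate and removes the epimerisable centre.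

**Step 6**
Reactants: 13 enol triflate
Product: 14 diene chromone
Conditions: Pd(OAc)2 (5 mol %), PPh3, HCO2H, n-Bu3N, DMF, 60 °C
Reagents that add atoms: none
Why: Palladium-catalysed formate reduction of the enol triflate (oxidative addition to zerovalent palladium, formate exchange, decarboxylation, C–H reductive elimination) replaces OTf by H and leaves the trisubstituted alkene exactly where the target has it.

**Step 7**
Reactants: 14 diene chromone; 15 iodomethane
Product: 17 cis-fused 9a-methyl chromanone, via lithium enolate 16 (not isolated)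
Conditions: LiBH(s-Bu)3, THF, −78 °C; then MeI, DMPU, −78 → 0 °C
Reagents that add atoms: iodomethane 15, CI
Why: Reductive alkylation of the vinylogous ester, in which conjugate hydride addition to C3a occurs on the face of the flat cyclopentene that carries the vinylic C2'–H (anti to the C6' CH(CH3) arm of the spiro ring) and enolate 16 is then methylated at C9a on the same convex face, so that 3a-H and 9a-CH3 become cis.

**Step 8**
Reactants: 17 cis-fused 9a-methyl chromanone; 18 4-methoxybenzyl alcohol
Product: 19 bis(4-methoxybenzyl) ether chromanone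
Conditions: 4-MeOC6H4CH2OH, NaH, DMF, 0 → 60 °C
Reagents that add atoms: 4-methoxybenzyl alcohol 18, COc1ccc(CO)cc1
Why: Twofold SNAr of the fluorides ortho and para to the aryl ketone by the sodium alkoxide is safe because the ketone has no α-hydrogen, so neither enolisation nor retro-oxa-Michael ring opening can occur.

**Step 9**
Reactants: 19 bis(4-methoxybenzyl) ether chromanone; 20 isobutylmagnesium bromide
Product: 21 tertiary benzylic alcohol
Conditions: i-BuMgBr, CeCl3, THF, −78 → 0 °C; aq NH4Cl
Reagents that add atoms: isobutylmagnesium bromide 20, CC(C)C[Mg]Br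
Why: The organocerium reagent made from the Grignard reagent and CeCl3 should add 1,2 to the hindered, non-enolisable aryl ketone without β-hydride reduction, entering from the convex face; the configuration of the new carbinol centre is of no consequence because it is ionised in step 10.

**Step 10**
Reactants: 21 tertiary benzylic alcohol
Product: 23 resorcinol chroman, via bis-ether chroman 22 (not isolated)
Conditions: CF3CO2H, Et3SiH (excess), CH2Cl2, −20 → 0 °C
Reagents that add atoms: none
Why: Ionic hydrogenation, in which CF3CO2H ionises the tertiary benzylic alcohol to a cation stabilised by three oxygen donors, Et3SiH delivers hydride to C9 on the convex face (the face of 9a-CH3 and 3a-H, anti to the cyclopentane and the spirocyclohexene) to set the isobutyl centre, and the same medium cleaves both 4-methoxybenzyl ethers while the silane intercepts the benzyl cation.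

**Step 11**
Reactants: 23 resorcinol chroman; 24 N,N-dimethylformamide; 25 water
Product: 27 target CNP0121396.1, via bis-iminium salt 26 (not isolated)
Conditions: POCl3, DMF, MeCN, 0 °C → rt; then H2O, 50 °C
Reagents that add atoms: N,N-dimethylformamide 24, CN(C)C=O; water 25, O
Why: Twofold Vilsmeier–Haack formylation of the phloroglucinol-type ring at its only two free positions, each ortho or para to all three oxygen donors, followed by hydrolysis of bis-iminium salt 26, should give the dialdehyde without affecting the isolated alkene.

**Compound list**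

1 | (−)-menthone, (2S,5R)-5-methyl-2-(propan-2-yl)cyclohexan-1-one | CC(C)[C@@H]1CC[C@@H](C)CC1=O | starting material
2 | ethyl formate | CCOC=O | starting material
3 | (2Z,3R,6S)-2-(hydroxymethylidene)-3-methyl-6-(propan-2-yl)cyclohexan-1-one | CC(C)[C@@H]1CC[C@@H](C)/C(=C/O)C1=O | intermediate
4 | allyl methyl carbonate | C=CCOC(=O)OC | starting material
5 | (1S,2R,5S)-2-methyl-6-oxo-5-(propan-2-yl)-1-(prop-2-en-1-yl)cyclohexane-1-carbaldehyde; allyl trans and formyl cis to the C2 methyl | CC(C)[C@@H]1CC[C@@H](C)[C@](C=O)(CC=C)C1=O | intermediate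
6 | (5S,7S,10R)-10-methyl-7-(propan-2-yl)spiro[4.5]decane-1,6-dione; C1 carbonyl cis and C4 methylene trans to the C10 methyl | O=C1CCC[C@@]12C(=O)[C@H](C(C)C)CC[C@H]2C | intermediate
7 | 2,4,6-trifluorobenzoyl chloride | O=C(Cl)c1c(F)cc(F)cc1F | starting material
8 | lithium C1–C2 enolate of the cyclopentanone of 6 | [Li+].[O-]C1=CCC[C@@]12C(=O)[C@H](C(C)C)CC[C@H]2C | intermediate (not isolated)
9 | lithium enolate of the 2-(2,4,6-trifluorobenzoyl) derivative of 6 | [Li+].[O-]C1=C(C(=O)c2c(F)cc(F)cc2F)CC[C@@]13C(=O)[C@H](C(C)C)CC[C@H]3C | intermediate (not isolated)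
10 | (3S,3'S,6'R)-6,8-difluoro-6'-methyl-3'-(propan-2-yl)-1,2-dihydro-9H-spiro[cyclopenta[b]chromene-3,1'-cyclohexane]-2',9-dione | O=C1c2c(F)cc(F)cc2OC2=C1CC[C@@]21C(=O)[C@H](C(C)C)CC[C@H]1C | intermediate
11 | N-phenylbis(trifluoromethanesulfonimide) | O=S(=O)(N(c1ccccc1)S(=O)(=O)C(F)(F)F)C(F)(F)F | starting material
12 | potassium C2'–C3' enolate of 10 | O=C1c2c(F)cc(F)cc2OC2=C1CC[C@@]21C([O-])=C(C(C)C)CC[C@H]1C.[K+] | intermediate (not isolated)
13 | (3S,6'R)-6,8-difluoro-6'-methyl-9-oxo-3'-(propan-2-yl)-1,2-dihydro-9H-spiro[cyclopenta[b]chromene-3,1'-cyclohex[2]en]-2'-yl trifluoromethanesulfonate | O=C1c2c(F)cc(F)cc2OC2=C1CC[C@@]21C(OS(=O)(=O)C(F)(F)F)=C(C(C)C)CC[C@H]1C | intermediate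
14 | (3R,6'R)-6,8-difluoro-6'-methyl-3'-(propan-2-yl)-1,2-dihydro-9H-spiro[cyclopenta[b]chromene-3,1'-cyclohex[2]en]-9-one | O=C1c2c(F)cc(F)cc2OC2=C1CC[C@@]21C=C(C(C)C)CC[C@H]1C | intermediate
15 | iodomethane | CI | starting material
16 | lithium C9–C9a enolate formed by conjugate reduction of 14 (3a-H on the face of C2') | [Li+].[O-]C1=C2CC[C@@]3(C=C(C(C)C)CC[C@H]3C)[C@@H]2Oc2cc(F)cc(F)c12 | intermediate (not isolated)
17 | (3R,3aS,6'R,9aR)-6,8-difluoro-6',9a-dimethyl-3'-(propan-2-yl)-1,2,3a,9a-tetrahydro-9H-spiro[cyclopenta[b]chromene-3,1'-cyclohex[2]en]-9-one; 3a-H and 9a-CH3 cis | O=C1c2c(F)cc(F)cc2O[C@@H]2[C@@]1(C)CC[C@@]21C=C(C(C)C)CC[C@H]1C | intermediate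
18 | 4-methoxybenzyl alcohol | COc1ccc(CO)cc1 | starting material
19 | (3R,3aS,6'R,9aR)-6,8-bis[(4-methoxyphenyl)methoxy] analogue of 17 | O=C1c2c(OCc3ccc(OC)cc3)cc(OCc3ccc(OC)cc3)cc2O[C@@H]2[C@@]1(C)CC[C@@]21C=C(C(C)C)CC[C@H]1C | intermediate
20 | isobutylmagnesium bromide | CC(C)C[Mg]Br | starting material
21 | (3R,3aS,6'R,9R,9aR)-9-hydroxy-9-(2-methylpropyl) carbinol from 19; OH on the cyclopentane face, isobutyl on the face of 9a-CH3 | O[C@@]1(CC(C)C)c2c(OCc3ccc(OC)cc3)cc(OCc3ccc(OC)cc3)cc2O[C@@H]2[C@@]1(C)CC[C@@]21C=C(C(C)C)CC[C@H]1C | intermediate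
22 | (3R,3aR,6'R,9R,9aS)-6,8-bis[(4-methoxyphenyl)methoxy]-9-(2-methylpropyl) chroman; 9-H, 9a-CH3 and 3a-H all cis | CC(C)C[C@H]1c2c(OCc3ccc(OC)cc3)cc(OCc3ccc(OC)cc3)cc2O[C@@H]2[C@@]1(C)CC[C@@]21C=C(C(C)C)CC[C@H]1C | intermediate (not isolated)
23 | (3R,3aR,6'R,9R,9aS)-6',9a-dimethyl-9-(2-methylpropyl)-3'-(propan-2-yl)-1,2,3a,9a-tetrahydro-9H-spiro[cyclopenta[b]chromene-3,1'-cyclohex[2]ene]-6,8-diol | CC(C)C[C@H]1c2c(O)cc(O)cc2O[C@@H]2[C@@]1(C)CC[C@@]21C=C(C(C)C)CC[C@H]1C | intermediate
24 | N,N-dimethylformamide | CN(C)C=O | starting material
25 | water | O | starting material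
26 | 5,7-bis(dimethyliminiomethyl) dichloride of 23 | CC(C)C[C@H]1c2c(O)c(C=[N+](C)C)c(O)c(C=[N+](C)C)c2O[C@@H]2[C@@]1(C)CC[C@@]21C=C(C(C)C)CC[C@H]1C.[Cl-].[Cl-] | intermediate (not isolated)
27 | CNP0121396.1, (3R,3aR,6'R,9R,9aS)-6,8-dihydroxy-6',9a-dimethyl-9-(2-methylpropyl)-3'-(propan-2-yl)-1,2,3a,9a-tetrahydro-9H-spiro[cyclopenta[b]chromene-3,1'-cyclohex[2]ene]-5,7-dicarbaldehyde | CC(C)C[C@H]1c2c(O)c(C=O)c(O)c(C=O)c2O[C@@H]2[C@@]1(C)CC[C@@]21C=C(C(C)C)CC[C@H]1C | target

**Step count and risks**

Total step count: 11. Longest linear sequence: 11 steps (from 1 to 27).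

Steps most likely to fail:

Step 7. Hydride transfer to the neopentyl-like C3a may be too slow, so that 1,2-reduction of the carbonyl or poor facial selectivity takes over. The fallback sets out from 14 and replaces hydride attack by electron transfer: SmI2 with HMPA and t-BuOH in THF at −78 °C should reduce the enone by protonation of the radical anion at C3a with a small proton donor, and the epimerisable C9a settles in the cis ring fusion, giving the unmethylated cis-fused chromanone F1. Deprotonation of this with LiN(SiMe3)2 at −78 °C and methylation of the ring-fusion enolate with MeI on its convex face comes back to the route at 17.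

Step 9. The branched alkyl reagent may transfer a β-hydride (reduction of the ketone) or fail to add to the deactivated, doubly flanked carbonyl. The fallback sets out from 19 and uses an sp2 nucleophile that has no transferable β-hydride: 2-methylprop-1-enylmagnesium bromide with CeCl3 in THF should give the allylic benzylic carbinol F2. CF3CO2H with Et3SiH then ionises it, reduces the allyl cation and the resulting electron-rich styrene by a second protonation and hydride transfer at C9 from the convex face, and cleaves both benzyl ethers, coming back to the route at 23.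

Step 10. The acid may protonate the trisubstituted alkene, and the liberated 4-methoxybenzyl cation may be captured by the electron-rich resorcinol ring in a Friedel–Crafts alkylation. The fallback sets out from 17 and separates deoxygenation from deprotection: NaOMe in MeOH/THF at 60 °C should give the dimethyl ether chromanone F3, and i-BuMgBr with CeCl3 the dimethoxy carbinol F4. BF3·OEt2 with Et3SiH in CH2Cl2 at −78 °C then deoxygenates it to the dimethoxy chroman F5 without any benzyl cation, and NaSEt in DMF at 140 °C cleaves both methyl ethers by SN2 attack at carbon, coming back to the route at 23.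

**Further compounds**

F1 | step 7 | (3R,6'R)-6,8-difluoro-6'-methyl-3'-(propan-2-yl)-1,2,3a,9a-tetrahydro-9H-spiro[cyclopenta[b]chromene-3,1'-cyclohex[2]en]-9-one, cis ring fusion, 3a-H on the face of C2' | O=C1c2c(F)cc(F)cc2O[C@@H]2[C@H]1CC[C@@]21C=C(C(C)C)CC[C@H]1C
F2 | step 9 | 9-hydroxy-9-(2-methylprop-1-en-1-yl) carbinol from 19, alkenyl group on the face of 9a-CH3 | O[C@@]1(C=C(C)C)c2c(OCc3ccc(OC)cc3)cc(OCc3ccc(OC)cc3)cc2O[C@@H]2[C@@]1(C)CC[C@@]21C=C(C(C)C)CC[C@H]1C
F3 | step 10 | 6,8-dimethoxy analogue of 17 | O=C1c2c(OC)cc(OC)cc2O[C@@H]2[C@@]1(C)CC[C@@]21C=C(C(C)C)CC[C@H]1C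
F4 | step 10 | 6,8-dimethoxy analogue of 21 | O[C@@]1(CC(C)C)c2c(OC)cc(OC)cc2O[C@@H]2[C@@]1(C)CC[C@@]21C=C(C(C)C)CC[C@H]1C
F5 | step 10 | 6,8-dimethoxy analogue of 22 | CC(C)C[C@H]1c2c(OC)cc(OC)cc2O[C@@H]2[C@@]1(C)CC[C@@]21C=C(C(C)C)CC[C@H]1C
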